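**Plan**
1. Retrosynthesis: the two pyran ether bonds O1–C2 and O1'–C2' are cut first, then the C6–C6' biaryl bond, then the C4–C3 bond of each half (ring A aldehyde plus ring B alkyne). Flavan numbering is used for these atoms in all intermediates; primes mark unit 2.
2. Enabling feature: in each unit O1 (on C8a of ring A) and O3 sit on the neighbouring carbons C2 and C3, and C2 is benzylic to ring B. A cis C2–C3 epoxide opened at C2 by the C8a phenol therefore closes ring C and leaves O3 as the free hydroxyl.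
3. Forward: aldehyde and alkyne give a propargylic alcohol, then the Z-allylic alcohol, then one cis-epoxy alcohol common to both halves. It is silylated and borylated (threo half, unit 2), or epimerised at C4 by oxidation and chelate-controlled reduction and silylated (erythro half, unit 1).
4. Suzuki coupling joins the halves, fluoride frees the two C8a phenols, and both rings C close in one step; desilylation and hydrogenolysis finish.
5. Stereochemistry: C4 from a BINOL–titanium alkynylation (one enantiomer serves both halves), C3 from hydroxyl-directed epoxidation of the Z-alkene, C4 of unit 1 from the chelate-controlled reduction, C2 and C2' from inversion in the epoxide opening.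

Key step: step 15

Assumption: (R)-BINOL/Ti(OiPr)4 is taken to deliver the alkynylzinc to the Re face of the ring A aldehyde (mirror image of the Si-face sense of the (S)-ligand); the antipodal ligand is used if the carbinol proves to be (S).

**Route**

Step 1
Reactants: 1 2,3,4-trihydroxybenzaldehyde
Product: 2 3,4-bis(benzyloxy)-2-hydroxybenzaldehyde
Conditions: BnBr (2.05 equiv), K2CO3 (2.1 equiv), acetone, reflux, N2
Reagents that add atoms: benzyl bromide, BrCc1ccccc1
Why: Williamson O-benzylation under weak base; the 2-hydroxyl is held in a hydrogen bond to the formyl oxygen and is the least nucleophilic, so alkylation should stop at O3 and O4, as in the classical 3,4-dibenzylation of 2,3,4-trihydroxyaryl carbonyl compounds.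

Step 2
Reactants: 2 3,4-bis(benzyloxy)-2-hydroxybenzaldehyde
Product: 3 3,4-bis(benzyloxy)-5-bromo-2-hydroxybenzaldehyde
Conditions: NBS (1.05 equiv), MeCN, 0 °C, dark
Reagents that add atoms: N-bromosuccinimide, BrN1C(=O)CCC1=O
Why: Electrophilic aromatic bromination; C5 is para to the free 2-hydroxyl, ortho to the 4-benzyloxy group and meta to the formyl group, so it is the only strongly activated open position.

Step 3
Reactants: 3 3,4-bis(benzyloxy)-5-bromo-2-hydroxybenzaldehyde
Product: 4 3,4-bis(benzyloxy)-5-bromo-2-[(triisopropylsilyl)oxy]benzaldehyde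
Conditions: TIPSOTf (1.3 equiv), 2,6-lutidine (2 equiv), CH2Cl2, 0 °C
Reagents that add atoms: triisopropylsilyl trifluoromethanesulfonate, CC(C)[Si](C(C)C)(C(C)C)OS(=O)(=O)C(F)(F)F
Why: Silylation of a hindered, hydrogen-bonded phenol with a silyl triflate; the bulky aryl TIPS ether should resist the organozinc, hydride and aqueous-base steps and O-to-O silyl migration, yet is later cleaved by fluoride far faster than an alkyl TBS ether.

Step 4
Reactants: 5 4-(benzyloxy)benzaldehyde
Product: 6 1-(benzyloxy)-4-ethynylbenzene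
Conditions: dimethyl (1-diazo-2-oxopropyl)phosphonate (1.3 equiv), K2CO3 (2 equiv), MeOH, rt
Reagents that add atoms: Ohira–Bestmann reagent (dimethyl (1-diazo-2-oxopropyl)phosphonate), COP(=O)(OC)C(=[N+]=[N-])C(C)=O
Why: Seyferth–Gilbert homologation in its Ohira–Bestmann form converts the non-enolisable aryl aldehyde into the terminal alkyne under mild carbonate conditions that leave the benzyl ether alone.

Step 5
Reactants: 4 3,4-bis(benzyloxy)-5-bromo-2-[(triisopropylsilyl)oxy]benzaldehyde; 6 1-(benzyloxy)-4-ethynylbenzene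
Product: 8 (1R)-1-{3,4-bis(benzyloxy)-5-bromo-2-[(triisopropylsilyl)oxy]phenyl}-3-[4-(benzyloxy)phenyl]prop-2-yn-1-ol, via ethyl(arylethynyl)zinc 7 (not isolated)
Conditions: 6 (2.2 equiv), Et2Zn (2.0 equiv), toluene, reflux, 1 h; then (R)-BINOL (20 mol%), Ti(OiPr)4 (50 mol%), Et2O, rt; then 4, rt; sat. aq. NH4Cl
Reagents that add atoms: diethylzinc, CC[Zn]CC (its ethylzinc unit is held only in intermediate 7)
Why: BINOL–titanium-catalysed enantioselective addition of an alkynylzinc to an aryl aldehyde; the (R)-ligand is expected to deliver the alkynyl group to the Re face of the formyl group, which sets C4 as (R) (the oxygenated aryl group ranks above the alkynyl group).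

Step 6
Reactants: 8 the (1R)-propargylic alcohol
Product: 9 (1R,2Z)-1-{3,4-bis(benzyloxy)-5-bromo-2-[(triisopropylsilyl)oxy]phenyl}-3-[4-(benzyloxy)phenyl]prop-2-en-1-ol
Conditions: H2 (1 atm), Pd/CaCO3 poisoned with Pb(OAc)2 (Lindlar catalyst), quinoline, EtOAc, rt
Reagents that add atoms: none
Why: Lindlar semihydrogenation adds hydrogen syn to the alkyne and stops at the Z-alkene, the poisoned catalyst leaving the aryl bromide, the benzyl ethers and the carbinol untouched.

Step 7
Reactants: 9 the (1R,2Z)-allylic alcohol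
Product: 10 (S)-{3,4-bis(benzyloxy)-5-bromo-2-[(triisopropylsilyl)oxy]phenyl}{(2R,3S)-3-[4-(benzyloxy)phenyl]oxiran-2-yl}methanol (threo cis-epoxy alcohol)
Conditions: mCPBA (1.3 equiv), CH2Cl2/aq. NaHCO3 (two-phase), 0 °C; chromatography on Et3N-deactivated silica
Reagents that add atoms: 3-chloroperoxybenzoic acid, OOC(=O)c1cccc(Cl)c1
Why: Hydroxyl-directed (Henbest) peracid epoxidation; allylic 1,3-strain in the Z-alkene holds the carbinol hydrogen in the alkene plane, so the hydrogen-bonded peracid should be delivered to the face bearing the hydroxyl and give the threo epoxy alcohol, the stereospecific syn oxygen transfer fixing the cis-epoxide with oxirane C2 (R) and C3 (S).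

Step 8
Reactants: 10 the threo cis-epoxy alcohol
Product: 11 tert-butyl[(S)-{3,4-bis(benzyloxy)-5-bromo-2-[(triisopropylsilyl)oxy]phenyl}{(2S,3S)-3-[4-(benzyloxy)phenyl]oxiran-2-yl}methoxy]dimethylsilane (threo arm bromide)
Conditions: TBSCl (1.5 equiv), imidazole (3 equiv), DMAP (cat.), DMF, rt
Reagents that add atoms: tert-butyldimethylsilyl chloride, CC(C)(C)[Si](C)(C)Cl
Why: Standard silylation of a secondary alcohol under weakly basic conditions that do not touch the acid-sensitive aryl epoxide; no stereocentre is affected (the oxirane C2 descriptor becomes S only through the CIP ranking of the silyl ether).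

Step 9
Reactants: 11 the threo arm bromide
Product: 12 threo arm pinacol boronate (11 with Br replaced by 4,4,5,5-tetramethyl-1,3,2-dioxaborolan-2-yl)
Conditions: B2pin2 (1.3 equiv), Pd(dppf)Cl2 (5 mol%), KOAc (3 equiv), 1,4-dioxane, 80 °C
Reagents that add atoms: bis(pinacolato)diboron, CC1(C)OB(OC1(C)C)B1OC(C)(C)C(C)(C)O1
Why: Miyaura borylation; zerovalent palladium inserts into the aryl C–Br bond and the acetate-activated diboron transfers the boryl group under anhydrous, weakly basic conditions that epoxide and silyl ethers should tolerate.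

Step 10
Reactants: 10 the threo cis-epoxy alcohol
Product: 13 {3,4-bis(benzyloxy)-5-bromo-2-[(triisopropylsilyl)oxy]phenyl}{(2S,3S)-3-[4-(benzyloxy)phenyl]oxiran-2-yl}methanone (cis-epoxy ketone)
Conditions: Dess–Martin periodinane (1.3 equiv), pyridine (3 equiv), CH2Cl2, 0 °C to rt
Reagents that add atoms: none
Why: Dess–Martin oxidation of the benzylic carbinol under pyridine buffering should give the cis-epoxy aryl ketone without touching the oxirane stereocentres, removing the C4 centre so that it can be set again.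

Step 11
Reactants: 13 the cis-epoxy ketone
Product: 14 (R)-{3,4-bis(benzyloxy)-5-bromo-2-[(triisopropylsilyl)oxy]phenyl}{(2R,3S)-3-[4-(benzyloxy)phenyl]oxiran-2-yl}methanol (erythro cis-epoxy alcohol)
Conditions: Zn(BH4)2 (1.0 equiv), Et2O, −30 °C; sat. aq. NH4Cl
Reagents that add atoms: none
Why: Chelation-controlled reduction of an α,β-epoxy ketone with Zn(BH4)2; zinc bridges the carbonyl and oxirane oxygens and hydride enters from the face away from the oxirane C–C bond, which should give the erythro epoxy alcohol, the (R)-C4 epimer of 10.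

Step 12
Reactants: 14 the erythro cis-epoxy alcohol
Product: 15 tert-butyl[(R)-{3,4-bis(benzyloxy)-5-bromo-2-[(triisopropylsilyl)oxy]phenyl}{(2S,3S)-3-[4-(benzyloxy)phenyl]oxiran-2-yl}methoxy]dimethylsilane (erythro arm bromide)
Conditions: TBSCl (1.5 equiv), imidazole (3 equiv), DMAP (cat.), DMF, rt
Reagents that add atoms: tert-butyldimethylsilyl chloride, CC(C)(C)[Si](C)(C)Cl
Why: The same silylation as in step 8 fixes the erythro arm as its C4 silyl ether with no change at any stereocentre.

Step 13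
Reactants: 12 the threo arm pinacol boronate; 15 the erythro arm bromide
Product: 16 2,2',3,3'-tetrakis(benzyloxy)-4,4'-bis[(triisopropylsilyl)oxy]-1,1'-biphenyl carrying at C5 the (R)-[(2S,3S)-3-(4-benzyloxyphenyl)oxiran-2-yl][(tert-butyldimethylsilyl)oxy]methyl group (erythro arm) and at C5' its (S)-carbinol epimer (threo arm)
Conditions: Pd(OAc)2 (5 mol%), SPhos (10 mol%), K3PO4 (3 equiv), THF/H2O (10:1), 45 °C
Reagents that add atoms: none
Why: Suzuki–Miyaura coupling of an aryl bromide with an aryl pinacol boronate forms the C6–C6' biaryl bond; the electron-rich biaryl phosphine should allow the two ortho-alkoxy partners to couple at 45 °C, where epoxides, silyl ethers and benzyl ethers are expected to survive, and with only one ortho substituent per ring no atropisomers arise.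

Step 14
Reactants: 16 the biaryl bis(epoxide) bis(aryl TIPS ether)
Product: 17 2,2',3,3'-tetrakis(benzyloxy)-5-{(R)-[(2S,3S)-3-(4-benzyloxyphenyl)oxiran-2-yl][(tert-butyldimethylsilyl)oxy]methyl}-5'-{(S)-[(2S,3S)-3-(4-benzyloxyphenyl)oxiran-2-yl][(tert-butyldimethylsilyl)oxy]methyl}-[1,1'-biphenyl]-4,4'-diol
Conditions: TBAF (2.5 equiv), AcOH (2.5 equiv), THF, −20 to 0 °C; pH 7 phosphate buffer; used without chromatography
Reagents that add atoms: none
Why: Fluoride-mediated desilylation; aryl silyl ethers are cleaved far faster than hindered secondary alkyl TBS ethers because phenoxide is the better leaving group, and the acetic acid buffer keeps the liberated phenols protonated so that the epoxides should stay intact until the next step.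

Step 15
Reactants: 17 the biaryl bis(cis-epoxy silyl ether) diphenol
Product: 18 (2R,2'R,3S,3'S,4R,4'S)-7,7',8,8'-tetrakis(benzyloxy)-2,2'-bis[4-(benzyloxy)phenyl]-4,4'-bis[(tert-butyldimethylsilyl)oxy]-[6,6'-bichromane]-3,3'-diol (unit 1 all-cis; unit 2 2,3-cis-3,4-trans)
Conditions: PPTS (20 mol%), CH2Cl2, −20 to 0 °C
Reagents that add atoms: none
Why: The pyridinium salt hydrogen-bonds to each oxirane oxygen while the neighbouring C8a phenol attacks the benzylic C2 from the side opposite the C2–O bond, an SN2-like opening that forms O1–C2 and O1'–C2' and leaves O3 and O3' as free hydroxyls. The closest known reaction type is the acid-mediated cyclisation of 2-hydroxyaryl epoxides used for flavan-3-ols and, at the ketone level, of 2'-hydroxychalcone epoxides to dihydroflavonols. Each ring C (O1, C2, C3, C4, C4a, C8a) closes in the 6-endo-tet mode, the breaking epoxide C–O bond lying inside the new ring. C2 and C2' are the new stereocentres and are set by inversion of the (S)-configured oxirane carbon, so the cis-epoxide should give the 2,3-cis (2R) arrangement in both units, while C3 and C4 are carried through unchanged (all-cis unit 1 from the erythro arm, 3,4-trans unit 2 from the threo arm). The step needs attack at C2 and not at C3 (5-exo), and bond formation before the C2–O bond ionises: C2 is benzylic to the 4-benzyloxyphenyl ring whereas C3 is flanked and inductively deactivated by the silyloxy-bearing C4, and the weak buffered acid at low temperature should keep the opening concerted. The silyl group on O4 rules out Payne-type epoxide migration and attack by the C4 oxygen.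

Step 16
Reactants: 18 the bis(4-O-silyl) dimer
Product: 19 (2R,2'R,3R,3'R,4R,4'S)-7,7',8,8'-tetrakis(benzyloxy)-2,2'-bis[4-(benzyloxy)phenyl]-[6,6'-bichromane]-3,3',4,4'-tetrol
Conditions: TBAF (3 equiv), THF, 0 °C to rt
Reagents that add atoms: none
Why: Fluoride cleavage of the two secondary TBS ethers; nothing else in the benzyl-protected dimer is fluoride- or base-sensitive and no stereocentre is touched (C3 and C3' return to the R descriptor by CIP ranking only).

Step 17
Reactants: 19 the hexabenzyl ether tetrol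
Product: 20 (2R,2'R,3R,3'R,4R,4'S)-2,2'-bis(4-hydroxyphenyl)-[6,6'-bichromane]-3,3',4,4',7,7',8,8'-octol (CNP0121763.1)
Conditions: H2 (1 atm), Pd(OH)2/C, THF/MeOH, rt, degassed solvents; filtration under argon
Reagents that add atoms: none
Why: Catalytic hydrogenolysis of the six benzyl ethers over Pd(OH)2/C under neutral conditions is the standard last step for flavan-3-ol polyphenols; the cyclic C2–O1 benzylic ethers and the C4 hydroxyls are expected to survive without acid, and the air-sensitive polyphenol is handled under argon.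

**Compound list**
1 | 2,3,4-trihydroxybenzaldehyde | O=Cc1ccc(O)c(O)c1O | starting material
2 | 3,4-bis(benzyloxy)-2-hydroxybenzaldehyde | O=Cc1ccc(OCc2ccccc2)c(OCc2ccccc2)c1O | intermediate
3 | 3,4-bis(benzyloxy)-5-bromo-2-hydroxybenzaldehyde | O=Cc1cc(Br)c(OCc2ccccc2)c(OCc2ccccc2)c1O | intermediate
4 | 3,4-bis(benzyloxy)-5-bromo-2-[(triisopropylsilyl)oxy]benzaldehyde | O=Cc1cc(Br)c(OCc2ccccc2)c(OCc2ccccc2)c1O[Si](C(C)C)(C(C)C)C(C)C | intermediate
5 | 4-(benzyloxy)benzaldehyde | O=Cc1ccc(OCc2ccccc2)cc1 | starting material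
6 | 1-(benzyloxy)-4-ethynylbenzene | C#Cc1ccc(OCc2ccccc2)cc1 | intermediate
7 | ethyl{[4-(benzyloxy)phenyl]ethynyl}zinc (not isolated) | CC[Zn]C#Cc1ccc(OCc2ccccc2)cc1 | intermediate
8 | (1R)-1-{3,4-bis(benzyloxy)-5-bromo-2-[(triisopropylsilyl)oxy]phenyl}-3-[4-(benzyloxy)phenyl]prop-2-yn-1-ol | O[C@H](C#Cc1ccc(OCc2ccccc2)cc1)c1cc(Br)c(OCc2ccccc2)c(OCc2ccccc2)c1O[Si](C(C)C)(C(C)C)C(C)C | intermediate
9 | (1R,2Z)-1-{3,4-bis(benzyloxy)-5-bromo-2-[(triisopropylsilyl)oxy]phenyl}-3-[4-(benzyloxy)phenyl]prop-2-en-1-ol | O[C@H](/C=C\c1ccc(OCc2ccccc2)cc1)c1cc(Br)c(OCc2ccccc2)c(OCc2ccccc2)c1O[Si](C(C)C)(C(C)C)C(C)C | intermediate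
10 | (S)-{3,4-bis(benzyloxy)-5-bromo-2-[(triisopropylsilyl)oxy]phenyl}{(2R,3S)-3-[4-(benzyloxy)phenyl]oxiran-2-yl}methanol (threo) | O[C@H]([C@H]1O[C@H]1c1ccc(OCc2ccccc2)cc1)c1cc(Br)c(OCc2ccccc2)c(OCc2ccccc2)c1O[Si](C(C)C)(C(C)C)C(C)C | intermediate
11 | tert-butyl[(S)-{3,4-bis(benzyloxy)-5-bromo-2-[(triisopropylsilyl)oxy]phenyl}{(2S,3S)-3-[4-(benzyloxy)phenyl]oxiran-2-yl}methoxy]dimethylsilane (threo arm bromide) | CC(C)(C)[Si](C)(C)O[C@H]([C@H]1O[C@H]1c1ccc(OCc2ccccc2)cc1)c1cc(Br)c(OCc2ccccc2)c(OCc2ccccc2)c1O[Si](C(C)C)(C(C)C)C(C)C | intermediate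
12 | threo arm pinacol boronate (11 with Br replaced by 4,4,5,5-tetramethyl-1,3,2-dioxaborolan-2-yl) | CC(C)(C)[Si](C)(C)O[C@H]([C@H]1O[C@H]1c1ccc(OCc2ccccc2)cc1)c1cc(B2OC(C)(C)C(C)(C)O2)c(OCc2ccccc2)c(OCc2ccccc2)c1O[Si](C(C)C)(C(C)C)C(C)C | intermediate
13 | {3,4-bis(benzyloxy)-5-bromo-2-[(triisopropylsilyl)oxy]phenyl}{(2S,3S)-3-[4-(benzyloxy)phenyl]oxiran-2-yl}methanone (cis-epoxy ketone) | O=C([C@H]1O[C@H]1c1ccc(OCc2ccccc2)cc1)c1cc(Br)c(OCc2ccccc2)c(OCc2ccccc2)c1O[Si](C(C)C)(C(C)C)C(C)C | intermediate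
14 | (R)-{3,4-bis(benzyloxy)-5-bromo-2-[(triisopropylsilyl)oxy]phenyl}{(2R,3S)-3-[4-(benzyloxy)phenyl]oxiran-2-yl}methanol (erythro) | O[C@@H]([C@H]1O[C@H]1c1ccc(OCc2ccccc2)cc1)c1cc(Br)c(OCc2ccccc2)c(OCc2ccccc2)c1O[Si](C(C)C)(C(C)C)C(C)C | intermediate
15 | tert-butyl[(R)-{3,4-bis(benzyloxy)-5-bromo-2-[(triisopropylsilyl)oxy]phenyl}{(2S,3S)-3-[4-(benzyloxy)phenyl]oxiran-2-yl}methoxy]dimethylsilane (erythro arm bromide) | CC(C)(C)[Si](C)(C)O[C@@H]([C@H]1O[C@H]1c1ccc(OCc2ccccc2)cc1)c1cc(Br)c(OCc2ccccc2)c(OCc2ccccc2)c1O[Si](C(C)C)(C(C)C)C(C)C | intermediate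
16 | 2,2',3,3'-tetrakis(benzyloxy)-5-{(R)-[(2S,3S)-3-(4-benzyloxyphenyl)oxiran-2-yl][(tert-butyldimethylsilyl)oxy]methyl}-5'-{(S)-[(2S,3S)-3-(4-benzyloxyphenyl)oxiran-2-yl][(tert-butyldimethylsilyl)oxy]methyl}-4,4'-bis[(triisopropylsilyl)oxy]-1,1'-biphenyl | CC(C)(C)[Si](C)(C)O[C@@H]([C@H]1O[C@H]1c1ccc(OCc2ccccc2)cc1)c1cc(-c2cc([C@H](O[Si](C)(C)C(C)(C)C)[C@H]3O[C@H]3c3ccc(OCc4ccccc4)cc3)c(O[Si](C(C)C)(C(C)C)C(C)C)c(OCc3ccccc3)c2OCc2ccccc2)c(OCc2ccccc2)c(OCc2ccccc2)c1O[Si](C(C)C)(C(C)C)C(C)C | intermediate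
17 | 2,2',3,3'-tetrakis(benzyloxy)-5-{(R)-[(2S,3S)-3-(4-benzyloxyphenyl)oxiran-2-yl][(tert-butyldimethylsilyl)oxy]methyl}-5'-{(S)-[(2S,3S)-3-(4-benzyloxyphenyl)oxiran-2-yl][(tert-butyldimethylsilyl)oxy]methyl}-[1,1'-biphenyl]-4,4'-diol | CC(C)(C)[Si](C)(C)O[C@@H]([C@H]1O[C@H]1c1ccc(OCc2ccccc2)cc1)c1cc(-c2cc([C@H](O[Si](C)(C)C(C)(C)C)[C@H]3O[C@H]3c3ccc(OCc4ccccc4)cc3)c(O)c(OCc3ccccc3)c2OCc2ccccc2)c(OCc2ccccc2)c(OCc2ccccc2)c1O | intermediate
18 | (2R,2'R,3S,3'S,4R,4'S)-7,7',8,8'-tetrakis(benzyloxy)-2,2'-bis[4-(benzyloxy)phenyl]-4,4'-bis[(tert-butyldimethylsilyl)oxy]-[6,6'-bichromane]-3,3'-diol | c6ccccc6COc1ccc([C@H]2Oc3c(cc(-c4cc5c(c(OCc6ccccc6)c4OCc6ccccc6)O[C@H](c4ccc(OCc6ccccc6)cc4)[C@H](O)[C@H]5O[Si](C)(C)C(C)(C)C)c(OCc6ccccc6)c3OCc6ccccc6)[C@@H](O[Si](C)(C)C(C)(C)C)[C@H]2O)cc1 | intermediate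
19 | (2R,2'R,3R,3'R,4R,4'S)-7,7',8,8'-tetrakis(benzyloxy)-2,2'-bis[4-(benzyloxy)phenyl]-[6,6'-bichromane]-3,3',4,4'-tetrol | c6ccccc6COc1ccc([C@H]2Oc3c(cc(-c4cc5c(c(OCc6ccccc6)c4OCc6ccccc6)O[C@H](c4ccc(OCc6ccccc6)cc4)[C@H](O)[C@H]5O)c(OCc6ccccc6)c3OCc6ccccc6)[C@@H](O)[C@H]2O)cc1 | intermediate
20 | (2R,2'R,3R,3'R,4R,4'S)-2,2'-bis(4-hydroxyphenyl)-[6,6'-bichromane]-3,3',4,4',7,7',8,8'-octol (CNP0121763.1) | Oc1ccc([C@H]2Oc3c(cc(-c4cc5c(c(O)c4O)O[C@H](c4ccc(O)cc4)[C@H](O)[C@H]5O)c(O)c3O)[C@@H](O)[C@H]2O)cc1 | target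

**Step count and risks**

Total step count: 17. Longest linear sequence: 14 steps (steps 1, 2, 3, 5, 6, 7, 10, 11, 12, 13, 14, 15, 16, 17).

Steps most likely to fail:

Step 15 (key ring closure). The C2–O bond of the electron-rich benzylic epoxide may ionise before the phenol arrives, which would erode the inversion at C2, or the phenol may attack C3 in the 5-exo mode. The fallback moves the closure from the acid-assisted to an anionic manifold. It sets out from 17, which is deprotonated with KHMDS (2.1 equiv) in THF at −78 °C to the dipotassium diphenoxide F1. On warming to 0 °C each phenoxide should open its epoxide by direct SN2 attack at the benzylic C2, with no cationic character at that carbon, and aqueous work-up brings the sequence back to the route at 18.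

Step 13 (biaryl coupling). Under warm aqueous base with palladium the epoxides or the aryl silyl ethers may be degraded, and the electron-rich ortho-alkoxy boronate may protodeboronate. The fallback is a base-free, anhydrous Stille coupling. It sets out from 11, which is stannylated with hexamethylditin and Pd(PPh3)4 in toluene at 90 °C to the aryltrimethylstannane F2. This is coupled with bromide 15 using Pd(PPh3)4 and CuI in DMF at 60 °C, which returns to the route at 16.

Step 17 (hydrogenolysis). Once the 4-hydroxyls are free, the benzylic C4–O bonds (or the C2–O1 bonds) may also be cleaved, and the product may oxidise during prolonged reduction. The fallback reverses the order of deprotection. It sets out from 18, which is hydrogenolysed first (H2, Pd(OH)2/C, EtOAc/MeOH) while the C4 oxygens are still shielded as TBS ethers, giving the hexaphenol bis(silyl ether) F3. The silyl groups are then removed with Et3N·3HF in MeCN under argon, which comes back to the route at the target 20.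

**Further compounds**
F1 | step 15 | dipotassium 4,4'-diphenoxide of 17 | [K+].[K+].CC(C)(C)[Si](C)(C)O[C@@H]([C@H]1O[C@H]1c1ccc(OCc2ccccc2)cc1)c1cc(-c2cc([C@H](O[Si](C)(C)C(C)(C)C)[C@H]3O[C@H]3c3ccc(OCc4ccccc4)cc3)c([O-])c(OCc3ccccc3)c2OCc2ccccc2)c(OCc2ccccc2)c(OCc2ccccc2)c1[O-]
F2 | step 13 | threo arm aryltrimethylstannane (11 with Br replaced by trimethylstannyl) | CC(C)(C)[Si](C)(C)O[C@H]([C@H]1O[C@H]1c1ccc(OCc2ccccc2)cc1)c1cc([Sn](C)(C)C)c(OCc2ccccc2)c(OCc2ccccc2)c1O[Si](C(C)C)(C(C)C)C(C)C
F3 | step 17 | (2R,2'R,3S,3'S,4R,4'S)-4,4'-bis[(tert-butyldimethylsilyl)oxy]-2,2'-bis(4-hydroxyphenyl)-[6,6'-bichromane]-3,3',7,7',8,8'-hexol | Oc1ccc([C@H]2Oc3c(cc(-c4cc5c(c(O)c4O)O[C@H](c4ccc(O)cc4)[C@H](O)[C@H]5O[Si](C)(C)C(C)(C)C)c(O)c3O)[C@@H](O[Si](C)(C)C(C)(C)C)[C@H]2O)cc1
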